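**Plan**

- Retrosynthesis: the C17 aldehyde comes from a primary alcohol and the C12–C13 bond from an alkyl bromide plus methyl (2Z)-3-bromobut-2-enoate. C12–Br and C17–OH both come from one temporary oxane ring (C8–C17–O–C12–C11–C9) opened at C12. Ring A is cut by a Robinson annulation (C1–C10, C4=C5) with reductive methylation, and ring B by a Diels–Alder reaction that cuts C7–C8 and C5–C6.
- Enabling feature: C6 and C7 are the only adjacent, unsubstituted carbons of ring B. C5 can be carried as a ketene acetal carbon (later the carbonyl that builds ring A), C10 bears only its methyl before ring A exists, and C8/C9 with their arms C17 and C11–C12 can be tied by one oxygen into a dihydropyran. The C5–C10–C9–C8 edge is therefore a 1-ethoxy-1-silyloxy diene, and C6–C7 a benzyl acrylate whose carboxyl is lost afterwards.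
- Forward order: oxane (bought) → ring B (step 3) → ring A (steps 5 and 6) → oxane opened, side chain joined, C17 oxidised.
- Stereochemistry: C8 is set by the chiral Lewis acid in step 3. The rest is relayed: H9 by hydrogenation cis to H8, C10 by Michael addition anti to C11, H5 by lithium/ammonia reduction, C3–OH by axial hydride attack. The Z alkene comes in with the bromoenoate.

Key step: step 3

Remark on the chemistry: the C17 formyl group of the target is axial (cis to the C10 methyl), the less stable C8 epimer, so C8 is kept as a non-epimerisable CH–CH2O centre and the aldehyde is released last without base. Locants C1–C20 are labdane numbers of the target, used for numbering only and not as a stereoparent. In isochromene names, C1 = C17, C3 = C12, C4 = C11, C4a = C9, C5 = C10, C6 = C5, C7 = C6, C8 = C7, C8a = C8.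

**Route**

Step 1
Reactants: 1 oxan-4-one; 2 triethyl 2-phosphonopropionate
Product: 3 ethyl 2-(oxan-4-ylidene)propanoate
Conditions: NaH, THF, 0 °C then reflux
Reagents that add atoms: none
Why: Horner–Wadsworth–Emmons olefination of a symmetric cyclic ketone should give the tetrasubstituted enoate with no E/Z question, because both ring arms are identical.

Step 2
Reactants: 3 ethyl 2-(oxan-4-ylidene)propanoate
Product: 5 tert-butyl{[2-(3,6-dihydro-2H-pyran-4-yl)-1-ethoxyprop-1-en-1-yl]oxy}dimethylsilane (the 1-ethoxy-1-silyloxy diene; ketene acetal geometry not controlled), via lithium dienolate 4 (not isolated)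
Conditions: LiN(iPr)2, THF/DMPU, −78 °C; then tBuMe2SiCl, −78 °C → rt; non-aqueous work-up
Reagents that add atoms: tert-butyldimethylsilyl chloride, CC(C)(C)[Si](C)(C)Cl
Why: Kinetic γ-deprotonation of a β,β-dialkyl enoate (the two ring CH2 groups are equivalent) followed by O-silylation is the standard entry to 1-alkoxy-1-silyloxy dienes, and the endocyclic C8=C9 bond holds the diene s-cis-capable with C17 outside.

Step 3
Reactants: 5 1-ethoxy-1-silyloxy diene; 6 benzyl acrylate
Product: 8 benzyl (8aR)-5-methyl-6-oxo-3,4,6,7,8,8a-hexahydro-1H-isochromene-7-carboxylate (keto/enol and C7 epimers), via cycloadduct silyl ketal 7 (not isolated)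
Conditions: oxazaborolidinium triflimide from α,α-diphenylprolinol, o-tolylboroxine and HNTf2 (10 mol%, using the prolinol enantiomer that gives 8), CH2Cl2, −78 °C; then 1 M HCl, THF, 0 °C
Reagents that add atoms: none
Why: Proposed new method: the boron Lewis acid binds the acrylate carbonyl and the electron-rich diene adds in an asynchronous endo [4+2] cycloaddition in which the C7–C8 bond (diene γ-terminus to acrylate β-carbon) leads and the C5–C6 bond closes, after which acid turns the mixed silyl ketal into the enone. The closest known reaction types are the oxazaborolidinium-catalysed Diels–Alder reaction of acrylates with 2-silyloxy dienes and the thermal Diels–Alder reaction of 1-alkoxy-1-silyloxy dienes with acrylates; new is a vinylketene silyl acetal under chiral Lewis acid control. Ring B closes in one suprafacial six-membered [4+2] event. C8 is the only stereocentre that survives and is set by the catalyst-shielded face of the s-trans acrylate together with the endo orientation, while C7 of the product is epimerisable and the ketal carbon becomes the carbonyl. The step needs regioselectivity (the two oxygens on C5 make C8 the nucleophilic terminus), endo and π-face selectivity (catalyst pocket), and suppression of silyl-cation catalysis and of open-chain Mukaiyama–Michael products (bulky silyl group, low temperature, non-coordinating counter-ion). Both antipodes of the prolinol are available, so the 8aR sense drawn can be enforced.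

Step 4
Reactants: 8 benzyl keto ester
Product: 10 (4aR,8aR)-5-methyloctahydro-6H-isochromen-6-one (cis ring fusion; both C5 epimers), via keto acid 9 (not isolated)
Conditions: H2 (4 atm), Pd/C, EtOAc, rt then 50 °C
Reagents that add atoms: none
Why: Hydrogenolysis of the benzyl ester, decarboxylation of the β-keto acid and hydrogenation of the tetrasubstituted enone should run in one pot, with hydrogen delivered to C9 on the convex face that carries H8, which gives the cis ring fusion usual for heterogeneous hydrogenation of ring-fusion enones.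

Step 5
Reactants: 10 cis-fused ketone; 11 ethyl vinyl ketone (pent-1-en-3-one)
Product: 13 tricyclic enone (8R,9R,10S)-12,17-epoxy-13,14,15,16,19-pentanorlabd-4-en-3-one, via diketone 12 (not isolated)
Conditions: NaOEt (0.2 equiv), EtOH, −10 °C → rt; then NaOEt (1.5 equiv), EtOH, reflux
Reagents that add atoms: none
Why: Robinson annulation through the more substituted enolate, in which C11 on C9 sits pseudoaxial to avoid allylic strain with the C10 methyl, so C1 enters anti to C11 and C20 ends cis to C11, as in annulations of 2,3-dialkylcyclohexanones.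

Step 6
Reactants: 13 tricyclic enone
Product: 15 (5S,8R,9R,10S)-12,17-epoxy-13,14,15,16-tetranorlabdan-3-one (A/B trans), via lithium enolate 14 (not isolated)
Conditions: Li, NH3(l)/THF, −78 °C; then MeI, −78 °C → rt
Reagents that add atoms: iodomethane, CI
Why: Birch-type reductive alkylation of the 4-methyl-4-en-3-one: axial protonation at C5 should give the trans A/B fusion (H5 anti to C20), and the regiodefined C3–C4 enolate is methylated at C4 to give the gem-dimethyl group.

Step 7
Reactants: 15 tricyclic ketone
Product: 16 (3R,5S,8R,9R,10S)-12,17-epoxy-13,14,15,16-tetranorlabdan-3-ol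
Conditions: NaBH4, MeOH, 0 °C
Reagents that add atoms: none
Why: Hydride reduction of a 4,4-dimethyl-3-oxo trans-decalin occurs by axial attack and should give the equatorial 3-alcohol, cis to C20.

Step 8
Reactants: 16 tricyclic alcohol
Product: 18 (2R,4aS,5R,6R,8aS)-5-(2-bromoethyl)-6-(hydroxymethyl)-1,1,4a-trimethyldecahydronaphthalen-2-ol, via bis(dimethylborinate) 17 (not isolated)
Conditions: Me2BBr (2.5 equiv), Et3N (1.1 equiv), CH2Cl2, 0 °C → rt; then aq. NaHCO3
Reagents that add atoms: bromodimethylborane, CB(C)Br
Why: Lewis-acid-assisted SN2 opening of a cyclic ether: after O-borylation, bromide should attack the less hindered α-carbon C12 (β-unbranched) and not C17 (β-branched, axial on ring B), which unmasks C12–Br and C17–OH without touching a stereocentre.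

Step 9
Reactants: 19 methyl but-2-ynoate
Product: 20 methyl (2Z)-3-bromobut-2-enoate
Conditions: LiBr (1.2 equiv), AcOH (1.5 equiv), MeCN, 80 °C
Reagents that add atoms: lithium bromide, [Li+].[Br-]
Why: Hydrobromination of a 2-alkynoate (bromide conjugate addition, then protonation) is an anti addition and should give the (Z)-3-bromo-2-enoate with Br cis to the ester.

Step 10
Reactants: 18 bromo diol; 20 methyl (2Z)-3-bromobut-2-enoate
Product: 21 methyl (2Z)-5-[(1R,2R,4aS,6R,8aS)-6-hydroxy-2-(hydroxymethyl)-5,5,8a-trimethyldecahydronaphthalen-1-yl]-3-methylpent-2-enoate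
Conditions: NiI2 (10 mol%), 4,4'-di-tert-butyl-2,2'-bipyridine (10 mol%), Mn powder (2 equiv), NaI (0.5 equiv), N,N-dimethylacetamide, rt
Reagents that add atoms: none
Why: Nickel-catalysed reductive cross-electrophile coupling of a primary alkyl bromide with an alkenyl bromide tolerates free hydroxyl groups and should join C12 to C13 with retention of alkene geometry, so the chain CH2 ends cis to the ester (13Z).

Step 11
Reactants: 21 diol ester
Product: 22 methyl (2Z)-5-[(1R,2R,4aS,6R,8aS)-2-formyl-6-hydroxy-5,5,8a-trimethyldecahydronaphthalen-1-yl]-3-methylpent-2-enoate (target)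
Conditions: TEMPO (0.1 equiv), PhI(OAc)2 (1.1 equiv), CH2Cl2, rt
Reagents that add atoms: none
Why: Oxoammonium oxidation (TEMPO with PhI(OAc)2) should convert the primary C17 alcohol to the aldehyde much faster than the hindered secondary C3 alcohol and runs without base, so the axial formyl group at C8 is not epimerised.

**Compound list**

1 | oxan-4-one | O=C1CCOCC1 | starting material
2 | triethyl 2-phosphonopropionate | CCOC(=O)C(C)P(=O)(OCC)OCC | starting material
3 | ethyl 2-(oxan-4-ylidene)propanoate | CCOC(=O)C(C)=C1CCOCC1 | intermediate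
4 | lithium 2-(3,6-dihydro-2H-pyran-4-yl)-1-ethoxyprop-1-en-1-olate (lithium dienolate) | CCOC([O-])=C(C)C1=CCOCC1.[Li+] | intermediate
5 | tert-butyl{[2-(3,6-dihydro-2H-pyran-4-yl)-1-ethoxyprop-1-en-1-yl]oxy}dimethylsilane | CCOC(O[Si](C)(C)C(C)(C)C)=C(C)C1=CCOCC1 | intermediate
6 | benzyl acrylate | C=CC(=O)OCc1ccccc1 | starting material
7 | benzyl (8aR)-6-ethoxy-5-methyl-6-(tert-butyldimethylsilyloxy)-3,4,6,7,8,8a-hexahydro-1H-isochromene-7-carboxylate (cycloadduct; C6/C7 mixture) | O3CCC1=C(C)C(OCC)(O[Si](C)(C)C(C)(C)C)C(C(=O)OCc2ccccc2)C[C@H]1C3 | intermediate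
8 | benzyl (8aR)-5-methyl-6-oxo-3,4,6,7,8,8a-hexahydro-1H-isochromene-7-carboxylate | O3CCC1=C(C)C(=O)C(C(=O)OCc2ccccc2)C[C@H]1C3 | intermediate
9 | (8aR)-5-methyl-6-oxo-3,4,6,7,8,8a-hexahydro-1H-isochromene-7-carboxylic acid | O3CCC1=C(C)C(=O)C(C(=O)O)C[C@H]1C3 | intermediate
10 | (4aR,8aR)-5-methyloctahydro-6H-isochromen-6-one (cis-fused; C5 epimers) | O3CC[C@@H]1[C@H](C3)CCC(=O)C1C | intermediate
11 | ethyl vinyl ketone (pent-1-en-3-one) | CCC(=O)C=C | starting material
12 | (4aR,5S,8aR)-5-methyl-5-(3-oxopentyl)octahydro-6H-isochromen-6-one | O3CC[C@@H]1[C@H](C3)CCC(=O)[C@@]1(C)CCC(=O)CC | intermediate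
13 | (8R,9R,10S)-12,17-epoxy-13,14,15,16,19-pentanorlabd-4-en-3-one (ring A 4-methyl enone; oxane C8–C17–O–C12–C11–C9 cis-fused to ring B; C20 cis to C11) | O3CC[C@@H]1[C@H](C3)CCC2=C(C)C(=O)CC[C@@]12C | intermediate
14 | lithium enolate (C3–O, C3=C4) of the trans-fused 4-methyl-3-ketone | O3CC[C@@H]1[C@H](C3)CC[C@@H]2C(C)=C([O-])CC[C@@]12C.[Li+] | intermediate
15 | (5S,8R,9R,10S)-12,17-epoxy-13,14,15,16-tetranorlabdan-3-one | O3CC[C@@H]1[C@H](C3)CC[C@@H]2C(C)(C)C(=O)CC[C@@]12C | intermediate
16 | (3R,5S,8R,9R,10S)-12,17-epoxy-13,14,15,16-tetranorlabdan-3-ol | O3CC[C@@H]1[C@H](C3)CC[C@@H]2C(C)(C)[C@H](O)CC[C@@]12C | intermediate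
17 | bis(dimethylborinate) of bromo diol 18 | BrCC[C@@H]1[C@H](COB(C)C)CC[C@@H]2C(C)(C)[C@H](OB(C)C)CC[C@@]12C | intermediate
18 | (2R,4aS,5R,6R,8aS)-5-(2-bromoethyl)-6-(hydroxymethyl)-1,1,4a-trimethyldecahydronaphthalen-2-ol | BrCC[C@@H]1[C@H](CO)CC[C@@H]2C(C)(C)[C@H](O)CC[C@@]12C | intermediate
19 | methyl but-2-ynoate | CC#CC(=O)OC | starting material
20 | methyl (2Z)-3-bromobut-2-enoate | COC(=O)/C=C(/C)Br | intermediate
21 | methyl (2Z)-5-[(1R,2R,4aS,6R,8aS)-6-hydroxy-2-(hydroxymethyl)-5,5,8a-trimethyldecahydronaphthalen-1-yl]-3-methylpent-2-enoate | COC(=O)/C=C(/C)CC[C@@H]1[C@H](CO)CC[C@@H]2C(C)(C)[C@H](O)CC[C@@]12C | intermediate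
22 | methyl (2Z)-5-[(1R,2R,4aS,6R,8aS)-2-formyl-6-hydroxy-5,5,8a-trimethyldecahydronaphthalen-1-yl]-3-methylpent-2-enoate | COC(=O)/C=C(/C)CC[C@@H]1[C@H](C=O)CC[C@@H]2C(C)(C)[C@H](O)CC[C@@]12C | target

**Summary**

Total step count: 11. Longest linear sequence: 10 (steps 1–8, 10, 11); step 9 is a one-step branch.

Steps most likely to fail:

1. Step 3 (Proposed new method). The process risks are a racemic background reaction catalysed by a silyl cation, open-chain vinylogous Michael addition without ring closure, and loss of endo control, which erodes the enantiopurity at C8. The fallback sets out from diene 5 and returns at ketone 10, with the stereochemistry taken from a stoichiometric auxiliary instead of a catalyst. A Lewis-acid-promoted Diels–Alder reaction of 5 with 3-acryloyl-4-benzyl-1,3-oxazolidin-2-one of the enantiomeric series that sets the 8aR configuration (Et2AlCl, CH2Cl2, −78 °C) should give the cycloadduct silyl ketal F1. Acidic work-up hydrolyses it to the β-keto imide F2, whose C8a diastereomers can be separated. LiOH/H2O2 followed by warming in dilute acid removes the auxiliary and the carboxyl to give the enone (8aR)-5-methyl-3,4,8,8a-tetrahydro-1H-isochromen-6(7H)-one F3. Hydrogenation over Pd/C as in step 4 then gives 10.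

2. Step 5. The process risks are Michael addition at the less hindered C6 methylene, double addition, and slow or poorly face-selective bond formation at the hindered C10. The fallback sets out from ketone 10 and returns at enone 13, replacing the equilibrating enolate by a regiodefined enol silane. Me3SiCl, NaI and Et3N in MeCN should give the more substituted trimethylsilyl enol ether (4aR,8aR)-5-methyl-6-(trimethylsilyloxy)-3,4,4a,7,8,8a-hexahydro-1H-isochromene F4. Mukaiyama–Michael addition of F4 to 11 (TiCl4, CH2Cl2, −78 °C) gives diketone 12 after aqueous work-up, and a separate aldol condensation (NaOMe, MeOH, reflux) gives 13.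

3. Step 10. The process risks are loss of the Z geometry through radical addition–elimination at the bromoenoate, homocoupling of either bromide, and re-closure of the bromo alcohol to the oxane. The fallback sets out from bromo diol 18 and returns at diol ester 21, replacing the reductive coupling by a preformed organozinc. Et3SiOTf and 2,6-lutidine give the bis(triethylsilyl) ether F5. Zinc insertion (Zn dust, catalytic I2, N,N-dimethylacetamide, 70 °C) gives the alkylzinc bromide F6. Negishi coupling with 20 under Pd(PPh3)4 (zerovalent palladium) should give the bis(triethylsilyl) ether of the diol ester F7 with retention of the Z geometry, and HF·pyridine then gives 21.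

Further compounds
F1 | step 3 | 4-benzyl-3-{[(8aR)-6-ethoxy-5-methyl-6-(tert-butyldimethylsilyloxy)-3,4,6,7,8,8a-hexahydro-1H-isochromen-7-yl]carbonyl}-1,3-oxazolidin-2-one (the SMILES of F1 and F2 omit the configuration of the auxiliary) | O3CCC1=C(C)C(OCC)(O[Si](C)(C)C(C)(C)C)C(C(=O)N4C(=O)OCC4Cc5ccccc5)C[C@H]1C3
F2 | step 3 | 4-benzyl-3-{[(8aR)-5-methyl-6-oxo-3,4,6,7,8,8a-hexahydro-1H-isochromen-7-yl]carbonyl}-1,3-oxazolidin-2-one | O3CCC1=C(C)C(=O)C(C(=O)N4C(=O)OCC4Cc5ccccc5)C[C@H]1C3
F3 | step 3 | (8aR)-5-methyl-3,4,8,8a-tetrahydro-1H-isochromen-6(7H)-one | O3CCC1=C(C)C(=O)CC[C@H]1C3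
F4 | step 5 | (4aR,8aR)-5-methyl-6-(trimethylsilyloxy)-3,4,4a,7,8,8a-hexahydro-1H-isochromene | O3CC[C@@H]1[C@H](C3)CCC(O[Si](C)(C)C)=C1C
F5 | step 10 | bis(triethylsilyl) ether of bromo diol 18 | BrCC[C@@H]1[C@H](CO[Si](CC)(CC)CC)CC[C@@H]2C(C)(C)[C@H](O[Si](CC)(CC)CC)CC[C@@]12C
F6 | step 10 | alkylzinc bromide from F5 | Br[Zn]CC[C@@H]1[C@H](CO[Si](CC)(CC)CC)CC[C@@H]2C(C)(C)[C@H](O[Si](CC)(CC)CC)CC[C@@]12C
F7 | step 10 | bis(triethylsilyl) ether of diol ester 21 | COC(=O)/C=C(/C)CC[C@@H]1[C@H](CO[Si](CC)(CC)CC)CC[C@@H]2C(C)(C)[C@H](O[Si](CC)(CC)CC)CC[C@@]12C
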